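**Retrosynthetic overview** (carotenoid numbering: C1 and C1′ are the two carbinol carbons; the oxirane is C3–C4)
1. Two Wittig disconnections (C7=C8 and C7′=C8′) give a left C15 epoxy-enal, a right C15 dihydroxy-dienal and a C20 bis(phosphonium) salt.
2. The C20 salt comes from the C10 dialdehyde and two C5 hydroxy-phosphonium units (C11=C12 and C11′=C12′).
3. The only ring, the 3,4-oxirane, is closed in the left arm by C–O bond formation: amine-catalysed vinylogous epoxidation of the (R)-dienal with H2O2.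
4. The two ends need opposite configurations at C2 and C2′, so both arms come from one racemic dienenitrile whose enantiomers are separated on a chiral phase; the right arm then gets a Markovnikov hydration of the prenyl group.
5. The racemic dienenitrile comes from prenylation of a β-hydroxy ester dianion followed by one-pot reduction/HWE olefination with a C5 phosphonate.

Assumption: phosphonate 4 is bought as its E/Z mixture (minor 2Z products are removed by chromatography), and the enantiomers of 6 are separated in one chromatographic run that is written as steps 3 and 4, because each collected fraction is a numbered compound of its own.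

**Step 1**
Reactants: 1 ethyl 3-hydroxy-3-methylbutanoate; 2 1-bromo-3-methylbut-2-ene (prenyl bromide)
Product: 3 rac-ethyl 2-(2-hydroxypropan-2-yl)-5-methylhex-4-enoate
Conditions: LiN(i-Pr)2 (2.2 equiv), THF, −78 to −30 °C; then 2, DMPU, −78 to −20 °C; H2O quench
Reagents that add atoms: none
Why: Fráter–Seebach-type C-alkylation of the β-hydroxy ester dianion with a reactive allylic bromide; the new stereocentre (later C2 and C2′) is made racemic on purpose because the two ends of the target need opposite configurations.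

**Step 2**
Reactants: 3 rac-ethyl 2-(2-hydroxypropan-2-yl)-5-methylhex-4-enoate; 4 diethyl [(2E)-3-cyano-2-methylprop-2-en-1-yl]phosphonate
Product: 6 rac-(2E,4E)-7-hydroxy-3,7-dimethyl-6-(3-methylbut-2-en-1-yl)octa-2,4-dienenitrile, via racemic hydroxy aldehyde 5 (not isolated)
Conditions: i-Bu2AlH (2.1 equiv), CH2Cl2, −78 °C; then 4 + LiN(SiMe3)2 (THF, −78 °C), warm to rt
Reagents that add atoms: none
Why: tandem ester reduction/Horner–Wadsworth–Emmons olefination in which the aluminium hemiacetal releases the retro-aldol-prone β-hydroxy aldehyde only in the presence of the phosphonate anion; the new disubstituted alkene forms E.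

**Step 3**
Reactants: 6 rac-(2E,4E)-7-hydroxy-3,7-dimethyl-6-(3-methylbut-2-en-1-yl)octa-2,4-dienenitrile
Product: 7 (2E,4E,6R)-7-hydroxy-3,7-dimethyl-6-(3-methylbut-2-en-1-yl)octa-2,4-dienenitrile
Conditions: preparative supercritical-fluid chromatography, amylose tris(3,5-dimethylphenylcarbamate) phase, CO2/MeOH, stacked injections; collect the (R)-enantiomer fraction
Reagents that add atoms: none
Why: resolution of a racemate by chiral-phase chromatography, a physical separation in which no bond is formed; the (R)-enantiomer serves the epoxide end and its configuration is assigned by crystal-structure analysis of a derivative.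

**Step 4**
Reactants: 6 rac-(2E,4E)-7-hydroxy-3,7-dimethyl-6-(3-methylbut-2-en-1-yl)octa-2,4-dienenitrile
Product: 8 (2E,4E,6S)-7-hydroxy-3,7-dimethyl-6-(3-methylbut-2-en-1-yl)octa-2,4-dienenitrile
Conditions: the other fraction of the same chromatographic run as step 3 (same phase and eluent); mixed fractions are re-injected
Reagents that add atoms: none
Why: resolution of a racemate by chiral-phase chromatography, in which the (S)-enantiomer is collected and not discarded because the non-epoxide end of the target needs this configuration, so the whole racemate is used.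

**Step 5**
Reactants: 7 (2E,4E,6R)-7-hydroxy-3,7-dimethyl-6-(3-methylbut-2-en-1-yl)octa-2,4-dienenitrile
Product: 9 (2E,4E,6R)-7-hydroxy-3,7-dimethyl-6-(3-methylbut-2-en-1-yl)octa-2,4-dienal
Conditions: i-Bu2AlH (2.2 equiv), toluene, −78 °C; then aqueous tartaric acid, 0 °C
Reagents that add atoms: water, O
Why: partial reduction of the conjugated nitrile to the N-aluminoimine and hydrolysis to the enal (standard nitrile-to-aldehyde reduction); the stereocentre is not touched.

**Step 6**
Reactants: 9 (2E,4E,6R)-7-hydroxy-3,7-dimethyl-6-(3-methylbut-2-en-1-yl)octa-2,4-dienal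
Product: 10 (2E)-3-{(2R,3R)-3-[(3R)-2-hydroxy-2,6-dimethylhept-5-en-3-yl]oxiran-2-yl}but-2-enal
Conditions: (S)-2-{bis[3,5-bis(trifluoromethyl)phenyl][(trimethylsilyl)oxy]methyl}pyrrolidine (20 mol %), 35% aq. H2O2 (1.5 equiv), CH2Cl2, 0 °C
Reagents that add atoms: hydrogen peroxide, OO
Why: Proposed new method: a vinylogous (1,6-) Weitz–Scheffer epoxidation under iminium catalysis, in which the amine condenses with 9 to the dienyl iminium ion, H2O2 adds at the δ-carbon C5 (the β-carbon is blocked by its methyl group and by the catalyst arm), and the peroxy-dienamine closes through its γ-carbon C4 onto the proximal peroxide oxygen with loss of hydroxide, forming both C–O bonds; the (S)-catalyst shields one face of the whole planar dienyl iminium so that oxygen goes to the open face and both new centres become R (reagent control over the weak bias of the neighbouring centre across an E-alkene), allylic strain with the C3 methyl in the dienamine forces closure to the trans-oxirane, and the electron-rich prenyl alkene is inert to the nucleophilic oxidant; the closest known reactions are the amine-catalysed 1,4-epoxidation of enals with H2O2 and amine-catalysed 1,6-additions to 3-substituted 2,4-dienals.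

**Step 7**
Reactants: 8 (2E,4E,6S)-7-hydroxy-3,7-dimethyl-6-(3-methylbut-2-en-1-yl)octa-2,4-dienenitrile
Product: 11 (2E,4E,6S)-7-hydroxy-6-(3-hydroxy-3-methylbutyl)-3,7-dimethylocta-2,4-dienenitrile
Conditions: Co(acac)2 (20 mol %), PhSiH3 (2.5 equiv), O2 (1 atm), THF/i-PrOH, 0 °C to rt
Reagents that add atoms: dioxygen, O=O
Why: Mukaiyama hydration (metal-hydride hydrogen-atom transfer, Markovnikov), expected to favour the electron-rich trisubstituted alkene over the nitrile-deactivated diene, with O2 trapping the tertiary radical before it can cyclise; no new stereocentre.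

**Step 8**
Reactants: 11 (2E,4E,6S)-7-hydroxy-6-(3-hydroxy-3-methylbutyl)-3,7-dimethylocta-2,4-dienenitrile
Product: 12 (2E,4E,6S)-7-hydroxy-6-(3-hydroxy-3-methylbutyl)-3,7-dimethylocta-2,4-dienal
Conditions: i-Bu2AlH (3.3 equiv), toluene, −78 °C; then aqueous tartaric acid, 0 °C
Reagents that add atoms: water, O
Why: the same nitrile-to-aldehyde reduction as in step 5, with two extra equivalents of hydride for the two hydroxyl groups.

**Step 9**
Reactants: 13 2-methyl-2-vinyloxirane (isoprene monoxide, racemic)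
Product: 14 [(2E)-4-hydroxy-3-methylbut-2-en-1-yl]triphenylphosphonium bromide
Conditions: PPh3·HBr (1.0 equiv), CH2Cl2, 0 °C to rt; recrystallise the E salt
Reagents that add atoms: triphenylphosphine hydrobromide, Br.P(c1ccccc1)(c1ccccc1)c1ccccc1
Why: acid-promoted SN2′ opening of the vinyl epoxide through the tertiary allylic cation, with the soft phosphine attacking the unhindered vinyl terminus (the same regiochemistry as the known halide openings of this epoxide).

**Step 10**
Reactants: 14 [(2E)-4-hydroxy-3-methylbut-2-en-1-yl]triphenylphosphonium bromide (2.3 equiv); 15 (2E,4E,6E)-2,7-dimethylocta-2,4,6-trienedial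
Product: 16 (2E,4E,6E,8E,10E,12E,14E)-2,6,11,15-tetramethylhexadeca-2,4,6,8,10,12,14-heptaene-1,16-diol
Conditions: NaOMe (2.4 equiv), CH2Cl2/MeOH, 0 °C to rt; then iodine (cat.), CH2Cl2, daylight; crystallise
Reagents that add atoms: none
Why: twofold Wittig olefination of the dialdehyde with a hydroxy-substituted allylic ylide (the free hydroxyl is tolerated in methanolic methoxide); the new double bonds are equilibrated to E and the all-E diol crystallises.

**Step 11**
Reactants: 16 (2E,4E,6E,8E,10E,12E,14E)-2,6,11,15-tetramethylhexadeca-2,4,6,8,10,12,14-heptaene-1,16-diol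
Product: 17 [(2E,4E,6E,8E,10E,12E,14E)-2,6,11,15-tetramethylhexadeca-2,4,6,8,10,12,14-heptaene-1,16-diyl]bis(triphenylphosphonium) dibromide
Conditions: PPh3·HBr (2.1 equiv), MeOH/CH2Cl2, rt
Reagents that add atoms: triphenylphosphine hydrobromide, Br.P(c1ccccc1)(c1ccccc1)c1ccccc1
Why: SN1-type substitution of the polyenylic alcohol through the delocalised cation, with the phosphine attacking the terminal carbon as in the standard conversion of polyenyl allylic alcohols into phosphonium salts.

**Step 12**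
Reactants: 17 [(2E,4E,6E,8E,10E,12E,14E)-2,6,11,15-tetramethylhexadeca-2,4,6,8,10,12,14-heptaene-1,16-diyl]bis(triphenylphosphonium) dibromide (2.0 equiv); 12 (2E,4E,6S)-7-hydroxy-6-(3-hydroxy-3-methylbutyl)-3,7-dimethylocta-2,4-dienal
Product: 18 [(2E,4E,6E,8E,10E,12E,14E,16E,18E,20E,22S)-23-hydroxy-22-(3-hydroxy-3-methylbutyl)-2,6,11,15,19,23-hexamethyltetracosa-2,4,6,8,10,12,14,16,18,20-decaen-1-yl]triphenylphosphonium bromide
Conditions: NaOMe (1.0 equiv), CH2Cl2/MeOH, −20 to 0 °C, slow addition of 12; chromatography (CH2Cl2/MeOH), excess 17 recovered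
Reagents that add atoms: none
Why: Wittig olefination of a semi-stabilised polyenyl ylide; with one equivalent of base and excess bis-salt the mono-ylide dominates, and the monocationic product is separated from neutral bis-adduct and dicationic 17 (any Z isomer at the new bond is carried on).

**Step 13**
Reactants: 18 [(2E,4E,6E,8E,10E,12E,14E,16E,18E,20E,22S)-23-hydroxy-22-(3-hydroxy-3-methylbutyl)-2,6,11,15,19,23-hexamethyltetracosa-2,4,6,8,10,12,14,16,18,20-decaen-1-yl]triphenylphosphonium bromide; 10 (2E)-3-{(2R,3R)-3-[(3R)-2-hydroxy-2,6-dimethylhept-5-en-3-yl]oxiran-2-yl}but-2-enal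
Product: 19 (2R,3R,4R,2′S)-3,4-epoxy-2′-(3-hydroxy-3-methylbutyl)-2-(3-methylbut-2-en-1-yl)-3′,4′-didehydro-1,2,1′,2′-tetrahydro-ψ,ψ-carotene-1,1′-diol (CNP0268815.3)
Conditions: NaOMe (1.1 equiv), CH2Cl2/MeOH, −10 °C to rt; then heptane/EtOAc, 70 °C, dark, N2; Et3N-deactivated SiO2
Reagents that add atoms: none
Why: Wittig olefination under mild methoxide conditions with the oxirane on the aldehyde partner (a carbanion next to the vinyl oxirane would open it); the hindered Z isomers at C7=C8 and C7′=C8′ revert thermally to all-E, and no stereocentre is touched.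

**Compound list**
1 | ethyl 3-hydroxy-3-methylbutanoate | CCOC(=O)CC(C)(C)O | starting material
2 | 1-bromo-3-methylbut-2-ene | CC(C)=CCBr | starting material
3 | rac-ethyl 2-(2-hydroxypropan-2-yl)-5-methylhex-4-enoate | CCOC(=O)C(CC=C(C)C)C(C)(C)O | intermediate
4 | diethyl [(2E)-3-cyano-2-methylprop-2-en-1-yl]phosphonate | CCOP(=O)(OCC)C/C(C)=C/C#N | starting material
5 | rac-2-(2-hydroxypropan-2-yl)-5-methylhex-4-enal (formed as its aluminium hemiacetal) | CC(C)=CCC(C=O)C(C)(C)O | intermediate
6 | rac-(2E,4E)-7-hydroxy-3,7-dimethyl-6-(3-methylbut-2-en-1-yl)octa-2,4-dienenitrile | CC(C)=CCC(/C=C/C(C)=C/C#N)C(C)(C)O | intermediate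
7 | (2E,4E,6R)-7-hydroxy-3,7-dimethyl-6-(3-methylbut-2-en-1-yl)octa-2,4-dienenitrile | CC(C)=CC[C@H](/C=C/C(C)=C/C#N)C(C)(C)O | intermediate
8 | (2E,4E,6S)-7-hydroxy-3,7-dimethyl-6-(3-methylbut-2-en-1-yl)octa-2,4-dienenitrile | CC(C)=CC[C@@H](/C=C/C(C)=C/C#N)C(C)(C)O | intermediate
9 | (2E,4E,6R)-7-hydroxy-3,7-dimethyl-6-(3-methylbut-2-en-1-yl)octa-2,4-dienal | CC(C)=CC[C@H](/C=C/C(C)=C/C=O)C(C)(C)O | intermediate
10 | (2E)-3-{(2R,3R)-3-[(3R)-2-hydroxy-2,6-dimethylhept-5-en-3-yl]oxiran-2-yl}but-2-enal | CC(C)=CC[C@H]([C@H]1O[C@@H]1/C(C)=C/C=O)C(C)(C)O | intermediate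
11 | (2E,4E,6S)-7-hydroxy-6-(3-hydroxy-3-methylbutyl)-3,7-dimethylocta-2,4-dienenitrile | CC(C)(O)CC[C@@H](/C=C/C(C)=C/C#N)C(C)(C)O | intermediate
12 | (2E,4E,6S)-7-hydroxy-6-(3-hydroxy-3-methylbutyl)-3,7-dimethylocta-2,4-dienal | CC(C)(O)CC[C@@H](/C=C/C(C)=C/C=O)C(C)(C)O | intermediate
13 | 2-methyl-2-vinyloxirane (racemic) | C=CC1(C)CO1 | starting material
14 | [(2E)-4-hydroxy-3-methylbut-2-en-1-yl]triphenylphosphonium bromide | OC/C(C)=C/C[P+](c1ccccc1)(c1ccccc1)c1ccccc1.[Br-] | intermediate
15 | (2E,4E,6E)-2,7-dimethylocta-2,4,6-trienedial | O=C/C(C)=C/C=C/C=C(C)/C=O | starting material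
16 | (2E,4E,6E,8E,10E,12E,14E)-2,6,11,15-tetramethylhexadeca-2,4,6,8,10,12,14-heptaene-1,16-diol | OC/C(C)=C/C=C/C(C)=C/C=C/C=C(C)/C=C/C=C(C)/CO | intermediate
17 | [(2E,4E,6E,8E,10E,12E,14E)-2,6,11,15-tetramethylhexadeca-2,4,6,8,10,12,14-heptaene-1,16-diyl]bis(triphenylphosphonium) dibromide | [Br-].[Br-].c1ccccc1[P+](c1ccccc1)(c1ccccc1)C/C(C)=C/C=C/C(C)=C/C=C/C=C(C)/C=C/C=C(C)/C[P+](c1ccccc1)(c1ccccc1)c1ccccc1 | intermediate
18 | [(2E,4E,6E,8E,10E,12E,14E,16E,18E,20E,22S)-23-hydroxy-22-(3-hydroxy-3-methylbutyl)-2,6,11,15,19,23-hexamethyltetracosa-2,4,6,8,10,12,14,16,18,20-decaen-1-yl]triphenylphosphonium bromide | [Br-].c1ccccc1[P+](c1ccccc1)(c1ccccc1)C/C(C)=C/C=C/C(C)=C/C=C/C=C(C)/C=C/C=C(C)/C=C/C=C(C)/C=C/[C@H](CCC(C)(C)O)C(C)(C)O | intermediate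
19 | (2R,3R,4R,2′S)-3,4-epoxy-2′-(3-hydroxy-3-methylbutyl)-2-(3-methylbut-2-en-1-yl)-3′,4′-didehydro-1,2,1′,2′-tetrahydro-ψ,ψ-carotene-1,1′-diol | CC(C)=CC[C@H]([C@H]1O[C@@H]1/C(C)=C/C=C/C(C)=C/C=C/C(C)=C/C=C/C=C(C)/C=C/C=C(C)/C=C/C=C(C)/C=C/[C@H](CCC(C)(C)O)C(C)(C)O)C(C)(C)O | target

**Totals**
Total step count: 13 (steps 3 and 4 are the two fractions of one chromatographic run). Longest linear sequence: 7 steps (1, 2, 4, 7, 8, 12, 13).

**Three steps most likely to fail**

1. The vinylogous epoxidation (step 6, the proposed new step). The risks are: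
- 1,4-addition at the methyl-bearing β-carbon instead of 1,6-addition;
- weak face control at the remote δ-carbon, possibly opposed by the neighbouring stereocentre (the unwanted oxirane diastereomer is separable);
- epimerisation of C6 through a trienamine.

The fallback uses known chemistry; it sets out from 3 and comes back to the route at 10. Ester 3 is reduced with i-Bu2AlH to the aluminium hemiacetal of the racemic aldehyde 5, which is olefinated in the same flask with the commercial ylide Ph3P=CHC(O)CH3 to rac-(3E)-6-hydroxy-6-methyl-5-(3-methylbut-2-en-1-yl)hept-3-en-2-one F1. The known amine-salt-catalysed epoxidation of acyclic enones with aqueous H2O2 is run to full conversion (9-amino-9-deoxy-epi-quinine bis(trifluoroacetate) or its pseudoenantiomer, whichever gives the required sense; dioxane, 50 °C, where the epoxide and not the peroxyhemiketal is obtained). Each enantiomer of F1 then gives a trans-epoxy ketone with the same catalyst-set configuration at the two new centres. The diastereomer from the (R)-enantiomer, 1-{(2S,3R)-3-[(3R)-2-hydroxy-2,6-dimethylhept-5-en-3-yl]oxiran-2-yl}ethan-1-one F2, is separated by chromatography from the diastereomer from the (S)-enantiomer, 1-{(2S,3R)-3-[(3S)-2-hydroxy-2,6-dimethylhept-5-en-3-yl]oxiran-2-yl}ethan-1-one F3, which is set aside. HWE olefination of F2 with (EtO)2P(O)CH2CN/NaH gives (2E)-3-{(2R,3R)-3-[(3R)-2-hydroxy-2,6-dimethylhept-5-en-3-yl]oxiran-2-yl}but-2-enenitrile F4 after chromatography, and i-Bu2AlH reduction with wet-SiO2 work-up gives 10.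

2. The hydration (step 7). Hydrogen-atom transfer to the conjugated dienenitrile may compete with hydration of the prenyl group. The fallback sets out from 3 and comes back at 11; it moves the hydration to the ester stage, where no conjugated acceptor is present. Ester 3 is hydrated under the same Co(acac)2/PhSiH3/O2 conditions to rac-ethyl 5-hydroxy-2-(2-hydroxypropan-2-yl)-5-methylhexanoate F5. Reduction with i-Bu2AlH (3.1 equiv) gives, as its aluminium hemiacetal in the flask, rac-5-hydroxy-2-(2-hydroxypropan-2-yl)-5-methylhexanal F6, and HWE olefination with 4 in the same flask, as in step 2, gives rac-(2E,4E)-7-hydroxy-6-(3-hydroxy-3-methylbutyl)-3,7-dimethylocta-2,4-dienenitrile F7. Separation on the chiral phase gives 11 and its enantiomer (2E,4E,6R)-7-hydroxy-6-(3-hydroxy-3-methylbutyl)-3,7-dimethylocta-2,4-dienenitrile F8, which is set aside.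

3. The mono-olefination (step 12). Mono-olefination of a bis-ylide is statistical and the mono-salt may be hard to purify. The fallback sets out from 16 and 12 and comes back at 18; it reverses the polarity of the first coupling, because mono-olefination of a symmetric polyene dialdehyde is clean. Diol 16 is oxidised with MnO2 to (2E,4E,6E,8E,10E,12E,14E)-2,6,11,15-tetramethylhexadeca-2,4,6,8,10,12,14-heptaenedial F9. Aldehyde 12 is reduced with NaBH4 to (2E,4E,6S)-6-(3-hydroxy-3-methylbutyl)-3,7-dimethylocta-2,4-diene-1,7-diol F10 and converted with PPh3·HBr into [(2E,4E,6S)-7-hydroxy-6-(3-hydroxy-3-methylbutyl)-3,7-dimethylocta-2,4-dien-1-yl]triphenylphosphonium bromide F11. Wittig reaction of F11 with excess F9 (NaOMe) gives (2E,4E,6E,8E,10E,12E,14E,16E,18E,20E,22S)-23-hydroxy-22-(3-hydroxy-3-methylbutyl)-2,6,11,15,19,23-hexamethyltetracosa-2,4,6,8,10,12,14,16,18,20-decaenal F12. NaBH4 reduction gives (2E,4E,6E,8E,10E,12E,14E,16E,18E,20E,22S)-22-(3-hydroxy-3-methylbutyl)-2,6,11,15,19,23-hexamethyltetracosa-2,4,6,8,10,12,14,16,18,20-decaene-1,23-diol F13, and PPh3·HBr converts F13 into 18.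

**Further compounds**
F1 | step 6 | rac-(3E)-6-hydroxy-6-methyl-5-(3-methylbut-2-en-1-yl)hept-3-en-2-one | CC(=O)/C=C/C(CC=C(C)C)C(C)(C)O
F2 | step 6 | 1-{(2S,3R)-3-[(3R)-2-hydroxy-2,6-dimethylhept-5-en-3-yl]oxiran-2-yl}ethan-1-one | CC(C)=CC[C@H]([C@H]1O[C@@H]1C(C)=O)C(C)(C)O
F3 | step 6 | 1-{(2S,3R)-3-[(3S)-2-hydroxy-2,6-dimethylhept-5-en-3-yl]oxiran-2-yl}ethan-1-one | CC(C)=CC[C@@H]([C@H]1O[C@@H]1C(C)=O)C(C)(C)O
F4 | step 6 | (2E)-3-{(2R,3R)-3-[(3R)-2-hydroxy-2,6-dimethylhept-5-en-3-yl]oxiran-2-yl}but-2-enenitrile | CC(C)=CC[C@H]([C@H]1O[C@@H]1/C(C)=C/C#N)C(C)(C)O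
F5 | step 7 | rac-ethyl 5-hydroxy-2-(2-hydroxypropan-2-yl)-5-methylhexanoate | CCOC(=O)C(CCC(C)(C)O)C(C)(C)O
F6 | step 7 | rac-5-hydroxy-2-(2-hydroxypropan-2-yl)-5-methylhexanal | CC(C)(O)CCC(C=O)C(C)(C)O
F7 | step 7 | rac-(2E,4E)-7-hydroxy-6-(3-hydroxy-3-methylbutyl)-3,7-dimethylocta-2,4-dienenitrile | CC(C)(O)CCC(/C=C/C(C)=C/C#N)C(C)(C)O
F8 | step 7 | (2E,4E,6R)-7-hydroxy-6-(3-hydroxy-3-methylbutyl)-3,7-dimethylocta-2,4-dienenitrile | CC(C)(O)CC[C@H](/C=C/C(C)=C/C#N)C(C)(C)O
F9 | step 12 | (2E,4E,6E,8E,10E,12E,14E)-2,6,11,15-tetramethylhexadeca-2,4,6,8,10,12,14-heptaenedial | O=C/C(C)=C/C=C/C(C)=C/C=C/C=C(C)/C=C/C=C(C)/C=O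
F10 | step 12 | (2E,4E,6S)-6-(3-hydroxy-3-methylbutyl)-3,7-dimethylocta-2,4-diene-1,7-diol | CC(C)(O)CC[C@@H](/C=C/C(C)=C/CO)C(C)(C)O
F11 | step 12 | [(2E,4E,6S)-7-hydroxy-6-(3-hydroxy-3-methylbutyl)-3,7-dimethylocta-2,4-dien-1-yl]triphenylphosphonium bromide | CC(C)(O)CC[C@@H](/C=C/C(C)=C/C[P+](c1ccccc1)(c1ccccc1)c1ccccc1)C(C)(C)O.[Br-]
F12 | step 12 | (2E,4E,6E,8E,10E,12E,14E,16E,18E,20E,22S)-23-hydroxy-22-(3-hydroxy-3-methylbutyl)-2,6,11,15,19,23-hexamethyltetracosa-2,4,6,8,10,12,14,16,18,20-decaenal | O=C/C(C)=C/C=C/C(C)=C/C=C/C=C(C)/C=C/C=C(C)/C=C/C=C(C)/C=C/[C@H](CCC(C)(C)O)C(C)(C)O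
F13 | step 12 | (2E,4E,6E,8E,10E,12E,14E,16E,18E,20E,22S)-22-(3-hydroxy-3-methylbutyl)-2,6,11,15,19,23-hexamethyltetracosa-2,4,6,8,10,12,14,16,18,20-decaene-1,23-diol | OC/C(C)=C/C=C/C(C)=C/C=C/C=C(C)/C=C/C=C(C)/C=C/C=C(C)/C=C/[C@H](CCC(C)(C)O)C(C)(C)O
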